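## Retrosynthetic overview

1. Numbering: oxolane O1, C2 (catechol ring), C3 (bears C9H2OH), C4 (bears carbinol C7 and the guaiacyl ring), C5 (CH2). The route rests on the C3–C4 bond of this ring. Its branches C9 and C7 lie on the same face (3,4-cis, the less stable arrangement) and C9 lies anti to the C2 aryl group. A vinyl group (C9 plus one carbon) and a carboxyl group (C7) take up this pattern after a ring-contracting ester-enolate Claisen rearrangement.
2. Endgame: the phenols are freed last (benzyl ethers). C9–OH comes from oxidative cleavage of the vinyl group, the C7 stereocentre from oxazaborolidine-catalysed reduction of aryl ketone 24, and the C7–aryl bond from Weinreb amide 19 and aryllithium 22.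
3. Key disconnection: the C3–C4 bond of acid 17 is traced back to nine-membered lactone 14 through the [3,3] shift of its silyl ketene acetal 15.
4. Lactone 14 comes from seco acid 12 (acyl C7–O bond). Acid 12 comes from aldehyde 1, alkyne 2 (the asymmetric alkynylation sets C2, the only stereocentre before the key step) and allyl bromide 5 (C5, C4, C7).
5. Ring order: the nine-membered lactone is closed in step 7 and contracted to the oxolane in step 8. A bicyclic lactol appears in step 13 and is opened in step 14. The three benzene rings are bought.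

Key step: step 8

Remarks on the chemistry:
- (a) The target numbering (O1, C2–C5, C7, C9) is used for the corresponding atoms of all intermediates.
- (b) The (S)-BINOL–Ti(OiPr)4 alkynylzinc system is assumed to attack the Si face of 1, as in its dialkylzinc additions. The configuration of 4 would be checked by Mosher ester analysis, and (R)-BINOL would be used if the sense were opposite.
- (c) Metal alkoxides, carboxylates and borate esters are not numbered when they differ from a listed compound only by a metal or boron on oxygen and are released on work-up.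

## Route

Step 1
Reactants: 1 3,4-bis(benzyloxy)benzaldehyde; 2 tert-butyldimethyl(prop-2-yn-1-yloxy)silane
Product: 4 (1R)-1-[3,4-bis(benzyloxy)phenyl]-4-[(tert-butyldimethylsilyl)oxy]but-2-yn-1-ol, via alkynyl(ethyl)zinc 3 (not isolated)
Conditions: 2 (2.2 equiv), Et2Zn (2.0 equiv), toluene, reflux; then (S)-BINOL (20 mol %), Ti(OiPr)4 (50 mol %), Et2O, rt; then 1, rt; aq. NH4Cl
Reagents that add atoms: diethylzinc, CC[Zn]CC (ethylzinc unit, present in 3 only)
Why: Titanium–BINOLate-catalysed asymmetric alkynylzinc addition, a reaction type at its best with aromatic aldehydes, should deliver the alkynyl group of 3 to the Si face of 1 and so set C2 (descriptor R here, because the alkynyl carbon outranks the aryl carbon).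

Step 2
Reactants: 4 (1R)-propargylic alcohol; 5 allyl bromide
Product: 6 tert-butyl({(4R)-4-[3,4-bis(benzyloxy)phenyl]-4-(prop-2-en-1-yloxy)but-2-yn-1-yl}oxy)dimethylsilane
Conditions: NaH, Bu4NI (cat.), THF, 0 °C → rt
Reagents that add atoms: none
Why: Williamson ether synthesis on the sodium alkoxide brings in C5, C4 and C7 without touching the C2–H bond, and it is preferred to an acrylate oxa-Michael addition because that reaction is reversible for a hindered secondary alcohol and a tert-butyl ester could later be removed only with acid that would ionise this doubly activated benzylic ether.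

Step 3
Reactants: 6 allyl ether
Product: 8 3-{[(1R)-1-[3,4-bis(benzyloxy)phenyl]-4-[(tert-butyldimethylsilyl)oxy]but-2-yn-1-yl]oxy}propan-1-ol, via B-alkyl-9-BBN adduct 7 (not isolated)
Conditions: 9-BBN (1.2 equiv), THF, 0 °C → rt; then 30% H2O2, 3 M NaOH, 0 °C
Reagents that add atoms: hydrogen peroxide, OO (oxygen of the new OH); 9-borabicyclo[3.3.1]nonane, C1CC2CCCC(C1)B2 (present in 7 only)
Why: Brown hydroboration–oxidation: 9-BBN adds to a terminal alkene much faster than to an internal alkyne flanked by two C–O bonds and puts boron on the terminal carbon, so alkaline H2O2 should give the primary alcohol with the alkyne intact.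

Step 4
Reactants: 8 primary alcohol
Product: 10 3-{[(1R)-1-[3,4-bis(benzyloxy)phenyl]-4-[(tert-butyldimethylsilyl)oxy]but-2-yn-1-yl]oxy}propanoic acid, via aldehyde 9 (not isolated)
Conditions: TEMPO (20 mol %), PhI(OAc)2 (2.3 equiv), MeCN–H2O 1:1, rt
Reagents that add atoms: water, O
Why: TEMPO/PhI(OAc)2 oxidation in wet MeCN takes the primary alcohol through aldehyde 9 and its hydrate to the acid at near-neutral pH, which spares the silyl ether, the benzyl ethers and the benzylic propargylic ether, and it is run before the semihydrogenation because the C2–H bond is least prone to hydride loss at the alkyne stage.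

Step 5
Reactants: 10 alkynyl acid
Product: 11 3-{[(1S,2Z)-1-[3,4-bis(benzyloxy)phenyl]-4-[(tert-butyldimethylsilyl)oxy]but-2-en-1-yl]oxy}propanoic acid
Conditions: H2 (1 atm), 5% Pd/CaCO3 poisoned with Pb(OAc)2, quinoline, EtOAc, rt
Reagents that add atoms: none
Why: Lindlar semihydrogenation adds H2 to one face of the adsorbed alkyne and so gives the Z-alkene that the key step needs, while lead and quinoline poisoning should hold back over-reduction, Z/E isomerisation and benzyl ether hydrogenolysis (the centre is unchanged in space; the descriptor becomes S because aryl outranks alkenyl).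

Step 6
Reactants: 11 Z-alkenyl acid
Product: 12 3-{[(1S,2Z)-1-[3,4-bis(benzyloxy)phenyl]-4-hydroxybut-2-en-1-yl]oxy}propanoic acid
Conditions: Bu4NF (2.5 equiv), THF, 0 °C → rt; cold dilute HCl to pH 4–5
Reagents that add atoms: none
Why: Fluoride-driven silyl ether cleavage; under these conditions the acid is present as its carboxylate, which cannot lose the β-alkoxide by retro-oxa-Michael elimination, and the mild acidification spares the benzylic allylic ether.

Step 7
Reactants: 12 seco acid
Product: 14 (6S,7Z)-6-[3,4-bis(benzyloxy)phenyl]-1,5-dioxacyclonon-7-en-2-one, via mixed anhydride 13 (not isolated)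
Conditions: 2-methyl-6-nitrobenzoic anhydride (1.3 equiv), DMAP (3 equiv), CH2Cl2 (final 1 mM), rt, 12 added by syringe pump over 14 h
Reagents that add atoms: 2-methyl-6-nitrobenzoic anhydride, Cc1cccc([N+](=O)[O-])c1C(=O)OC(=O)c1c(C)cccc1[N+](=O)[O-] (aroyl unit, present in 13 only)
Why: Shiina macrolactonisation: mixed anhydride 13 is formed and acyl-transferred by DMAP at room temperature under pseudo-high dilution, the Z-alkene and the ring oxygen remove transannular H/H contacts and bring the chain ends together, and the mild temperature limits E1cB loss of the β-alkoxide from the activated acyl group.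

Step 8
Reactants: 14 nine-membered lactone
Product: 17 (3R,4S,5S)-5-[3,4-bis(benzyloxy)phenyl]-4-ethenyloxolane-3-carboxylic acid, via silyl ketene acetal 15 (not isolated), via trimethylsilyl ester 16 (not isolated)
Conditions: Me3SiCl/Et3N (1:1, 6 equiv), THF, −95 °C; LiN(SiMe3)2 (2.5 equiv) added dropwise; −95 °C → rt, then 60 °C; aq. NaH2PO4/citric acid (pH 4–5)
Reagents that add atoms: chlorotrimethylsilane, C[Si](C)(C)Cl (silyl group, present in 15 and 16 only)
Why: LiN(SiMe3)2 removes an α-proton (future C4) while Me3SiCl is already present, so the lactone enolate, which carries O1 as a β-leaving group, is O-silylated to the ring-cis ketene acetal 15 before it can open by retro-oxa-Michael elimination; on warming, 15 undergoes a concerted suprafacial [3,3] shift that makes C3–C4, breaks the allylic C–O bond and moves the alkene out of the ring as the vinyl group, and silyl ester 16 is hydrolysed on work-up. The closest known reaction type is the Ireland–Claisen ring contraction of unsaturated medium-ring lactones by four atoms, established for all-carbon, nitrogen-bridged and oxygen-bridged nine-membered rings, and the internal Me3SiCl quench is the established answer to ester enolates with β-leaving groups. The oxolane is closed transannularly (nine atoms to five), formally 5-exo-trig at the alkene with the ketene acetal C=C exocyclic to the new ring. C3 and C4: both C=C bonds are cis within the ring and only C5, O1 and C2 join their reacting ends, so only a boat-shaped six-atom array is within reach, and it puts carboxyl and vinyl on the same face (3,4-cis). C3 relative to C2: in the Z-alkene the C2–H bond must lie near the alkene plane, facing the allylic CH2O, to escape allylic 1,3-strain, which leaves O1 (and with it the incoming C4) on one face and the aryl group on the other, so vinyl and aryl end up trans and the (S)-centre of 14 fixes the absolute sense as (3R,4S,5S). The step therefore needs silylation to outrun elimination and one of four diastereomers to form; the first is secured by the low-temperature internal quench, the second by the ring geometry and the single stereocentre C2.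

Step 9
Reactants: 17 cis acid
Product: 19 (3R,4S,5S)-5-[3,4-bis(benzyloxy)phenyl]-4-ethenyl-N-methoxy-N-methyloxolane-3-carboxamide, via acyl imidazolide 18 (not isolated)
Conditions: 1,1'-carbonyldiimidazole (1.2 equiv), CH2Cl2, 0 °C → rt; then MeNH(OMe)·HCl (1.5 equiv), rt
Reagents that add atoms: N,O-dimethylhydroxylamine hydrochloride, CNOC.Cl; 1,1'-carbonyldiimidazole, O=C(n1ccnc1)n1ccnc1 (imidazolyl unit, present in 18 only)
Why: Acyl imidazolide activation followed by aminolysis (Weinreb amide synthesis) needs no strong base, so the epimerisable cis centre C4 should be kept.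

Step 10
Reactants: 20 4-bromo-2-methoxyphenol
Product: 21 1-(benzyloxy)-4-bromo-2-methoxybenzene
Conditions: BnBr, K2CO3, DMF, rt
Reagents that add atoms: benzyl bromide, BrCc1ccccc1
Why: Williamson benzylation masks the acidic phenol before the halogen–lithium exchange with the same group as on the catechol, so that one final step frees all three phenols.

Step 11
Reactants: 21 aryl bromide (1.5 equiv); 19 Weinreb amide
Product: 24 [(3R,4S,5S)-5-[3,4-bis(benzyloxy)phenyl]-4-ethenyloxolan-3-yl][4-(benzyloxy)-3-methoxyphenyl]methanone, via aryllithium 22 (not isolated), via lithium hemiaminal adduct 23 (not isolated)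
Conditions: 21, n-BuLi (1.45 equiv), THF, −78 °C; then 19, −78 °C; aq. NH4Cl at −78 °C
Reagents that add atoms: n-butyllithium, [Li]CCCC (lithium, present in 22 and 23 only)
Why: Bromine–lithium exchange and Weinreb ketone synthesis: the chelated adduct 23 persists until the cold quench, so only one aryl group adds and the C4-epimerisable β-alkoxy ketone never meets a strong base.

Step 12
Reactants: 24 aryl ketone
Product: 25 (R)-[(3R,4S,5S)-5-[3,4-bis(benzyloxy)phenyl]-4-ethenyloxolan-3-yl][4-(benzyloxy)-3-methoxyphenyl]methanol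
Conditions: (S)-Me-CBS oxazaborolidine [(3aS)-1-methyl-3,3-diphenyltetrahydro-1H,3H-pyrrolo[1,2-c][1,3,2]oxazaborole, 30 mol %], catecholborane (2 equiv), toluene, −78 → −40 °C; MeOH, then carbonate buffer wash
Reagents that add atoms: none
Why: Corey–Bakshi–Shibata reduction: with the aryl group in the "large" position the (S)-catalyst should deliver hydride to the Si face of C7 (the sense in which acetophenone gives (R)-1-phenylethanol) and set 7R, and catecholborane at low temperature replaces BH3 because it does not hydroborate the vinyl group.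

Step 13
Reactants: 25 (7R)-alcohol
Product: 28 8-[3,4-bis(benzyloxy)phenyl]-4-[4-(benzyloxy)-3-methoxyphenyl]-3,7-dioxabicyclo[3.3.0]octan-2-ol (cis-fused lactol; C2 C3 C4 C7 as in 25; lactol carbon C9 as anomer mixture), via vicinal diol 26 (not isolated), via hydroxy aldehyde 27 (not isolated)
Conditions: OsO4 (2 mol %), NaIO4 (4 equiv), 2,6-lutidine (2 equiv), 1,4-dioxane–H2O 3:1, rt; taken on crude
Reagents that add atoms: osmium tetroxide, O=[Os](=O)(=O)=O (delivers the oxygens of 26, catalytic); sodium periodate, [Na+].[O-]I(=O)(=O)=O (terminal source of oxygen)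
Why: Lemieux–Johnson oxidation: OsO4 dihydroxylates the only alkene, periodate cleaves diol 26, and aldehyde 27 is captured by the cis C7–OH as the cis-fused lactol 28, which should protect C3 from epimerisation (2,6-lutidine keeps the medium near neutral for the benzylic alcohol).

Step 14
Reactants: 28 lactol
Product: 29 (R)-[(3R,4R,5S)-5-[3,4-bis(benzyloxy)phenyl]-4-(hydroxymethyl)oxolan-3-yl][4-(benzyloxy)-3-methoxyphenyl]methanol
Conditions: NaBH4, THF–MeOH, 0 °C
Reagents that add atoms: none
Why: Borohydride reduction of the aldehyde tautomer in equilibrium with the lactol opens the second ring to the C7,C9-diol without touching a stereocentre.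

Step 15
Reactants: 29 tribenzyl ether
Product: 30 4-[(2S,3R,4R)-4-[(R)-hydroxy(4-hydroxy-3-methoxyphenyl)methyl]-3-(hydroxymethyl)oxolan-2-yl]benzene-1,2-diol
Conditions: H2 (1 atm), 10% Pd/C, EtOAc–EtOH 1:1, rt, monitored closely; filtered under argon
Reagents that add atoms: none
Why: Catalytic hydrogenolysis: aryl benzyl ethers are cleaved on Pd/C at 1 atm in a neutral solvent much faster than the secondary benzylic alcohol C7–OH or the cyclic benzylic ether C2–O1, which need acid, heat or long exposure, so the reaction is stopped as soon as the third benzyl group is gone.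

## Compound list

1 | 3,4-bis(benzyloxy)benzaldehyde | O=Cc1ccc(OCc2ccccc2)c(OCc2ccccc2)c1 | starting material
2 | tert-butyldimethyl(prop-2-yn-1-yloxy)silane | C#CCO[Si](C)(C)C(C)(C)C | starting material
3 | ethyl{3-[(tert-butyldimethylsilyl)oxy]prop-1-yn-1-yl}zinc (formed in the flask) | CC[Zn]C#CCO[Si](C)(C)C(C)(C)C | intermediate
4 | (1R)-1-[3,4-bis(benzyloxy)phenyl]-4-[(tert-butyldimethylsilyl)oxy]but-2-yn-1-ol | O[C@H](c1ccc(OCc2ccccc2)c(OCc2ccccc2)c1)C#CCO[Si](C)(C)C(C)(C)C | intermediate
5 | allyl bromide | C=CCBr | starting material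
6 | tert-butyl({(4R)-4-[3,4-bis(benzyloxy)phenyl]-4-(prop-2-en-1-yloxy)but-2-yn-1-yl}oxy)dimethylsilane | C=CCO[C@H](c1ccc(OCc2ccccc2)c(OCc2ccccc2)c1)C#CCO[Si](C)(C)C(C)(C)C | intermediate
7 | 9-(3-{[(1R)-1-[3,4-bis(benzyloxy)phenyl]-4-[(tert-butyldimethylsilyl)oxy]but-2-yn-1-yl]oxy}propyl)-9-borabicyclo[3.3.1]nonane (formed in the flask) | C1CC2CCCC(C1)B2CCCO[C@H](c1ccc(OCc2ccccc2)c(OCc2ccccc2)c1)C#CCO[Si](C)(C)C(C)(C)C | intermediate
8 | 3-{[(1R)-1-[3,4-bis(benzyloxy)phenyl]-4-[(tert-butyldimethylsilyl)oxy]but-2-yn-1-yl]oxy}propan-1-ol | OCCCO[C@H](c1ccc(OCc2ccccc2)c(OCc2ccccc2)c1)C#CCO[Si](C)(C)C(C)(C)C | intermediate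
9 | 3-{[(1R)-1-[3,4-bis(benzyloxy)phenyl]-4-[(tert-butyldimethylsilyl)oxy]but-2-yn-1-yl]oxy}propanal (formed in the flask) | O=CCCO[C@H](c1ccc(OCc2ccccc2)c(OCc2ccccc2)c1)C#CCO[Si](C)(C)C(C)(C)C | intermediate
10 | 3-{[(1R)-1-[3,4-bis(benzyloxy)phenyl]-4-[(tert-butyldimethylsilyl)oxy]but-2-yn-1-yl]oxy}propanoic acid | OC(=O)CCO[C@H](c1ccc(OCc2ccccc2)c(OCc2ccccc2)c1)C#CCO[Si](C)(C)C(C)(C)C | intermediate
11 | 3-{[(1S,2Z)-1-[3,4-bis(benzyloxy)phenyl]-4-[(tert-butyldimethylsilyl)oxy]but-2-en-1-yl]oxy}propanoic acid | OC(=O)CCO[C@H](c1ccc(OCc2ccccc2)c(OCc2ccccc2)c1)/C=C\CO[Si](C)(C)C(C)(C)C | intermediate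
12 | 3-{[(1S,2Z)-1-[3,4-bis(benzyloxy)phenyl]-4-hydroxybut-2-en-1-yl]oxy}propanoic acid | OC(=O)CCO[C@H](c1ccc(OCc2ccccc2)c(OCc2ccccc2)c1)/C=C\CO | intermediate
13 | mixed anhydride of 12 and 2-methyl-6-nitrobenzoic acid (formed in the flask) | Cc1cccc([N+](=O)[O-])c1C(=O)OC(=O)CCO[C@H](c1ccc(OCc2ccccc2)c(OCc2ccccc2)c1)/C=C\CO | intermediate
14 | (6S,7Z)-6-[3,4-bis(benzyloxy)phenyl]-1,5-dioxacyclonon-7-en-2-one | O=C1CCO[C@H](c2ccc(OCc3ccccc3)c(OCc3ccccc3)c2)/C=C\CO1 | intermediate
15 | (2E,6S,7Z)-6-[3,4-bis(benzyloxy)phenyl]-2-[(trimethylsilyl)oxy]-1,5-dioxacyclonona-2,7-diene, both C=C cis within the ring (formed in the flask) | C[Si](C)(C)O/C1=C/CO[C@H](c2ccc(OCc3ccccc3)c(OCc3ccccc3)c2)/C=C\CO1 | intermediate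
16 | trimethylsilyl (3R,4S,5S)-5-[3,4-bis(benzyloxy)phenyl]-4-ethenyloxolane-3-carboxylate (formed in the flask) | C[Si](C)(C)OC(=O)[C@H]1CO[C@H](c2ccc(OCc3ccccc3)c(OCc3ccccc3)c2)[C@H]1C=C | intermediate
17 | (3R,4S,5S)-5-[3,4-bis(benzyloxy)phenyl]-4-ethenyloxolane-3-carboxylic acid | OC(=O)[C@H]1CO[C@H](c2ccc(OCc3ccccc3)c(OCc3ccccc3)c2)[C@H]1C=C | intermediate
18 | [(3R,4S,5S)-5-[3,4-bis(benzyloxy)phenyl]-4-ethenyloxolan-3-yl](1H-imidazol-1-yl)methanone (formed in the flask) | O=C(n1ccnc1)[C@H]1CO[C@H](c2ccc(OCc3ccccc3)c(OCc3ccccc3)c2)[C@H]1C=C | intermediate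
19 | (3R,4S,5S)-5-[3,4-bis(benzyloxy)phenyl]-4-ethenyl-N-methoxy-N-methyloxolane-3-carboxamide | CON(C)C(=O)[C@H]1CO[C@H](c2ccc(OCc3ccccc3)c(OCc3ccccc3)c2)[C@H]1C=C | intermediate
20 | 4-bromo-2-methoxyphenol | COc1cc(Br)ccc1O | starting material
21 | 1-(benzyloxy)-4-bromo-2-methoxybenzene | COc1cc(Br)ccc1OCc1ccccc1 | intermediate
22 | [4-(benzyloxy)-3-methoxyphenyl]lithium (formed in the flask) | COc1cc([Li])ccc1OCc1ccccc1 | intermediate
23 | lithium N-methoxy-N-methyl hemiaminal adduct of 22 and 19, new carbon undefined (formed in the flask) | COc1cc(C(O[Li])(N(C)OC)[C@H]2CO[C@H](c3ccc(OCc4ccccc4)c(OCc4ccccc4)c3)[C@H]2C=C)ccc1OCc1ccccc1 | intermediate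
24 | [(3R,4S,5S)-5-[3,4-bis(benzyloxy)phenyl]-4-ethenyloxolan-3-yl][4-(benzyloxy)-3-methoxyphenyl]methanone | COc1cc(C(=O)[C@H]2CO[C@H](c3ccc(OCc4ccccc4)c(OCc4ccccc4)c3)[C@H]2C=C)ccc1OCc1ccccc1 | intermediate
25 | (R)-[(3R,4S,5S)-5-[3,4-bis(benzyloxy)phenyl]-4-ethenyloxolan-3-yl][4-(benzyloxy)-3-methoxyphenyl]methanol | COc1cc([C@H](O)[C@H]2CO[C@H](c3ccc(OCc4ccccc4)c(OCc4ccccc4)c3)[C@H]2C=C)ccc1OCc1ccccc1 | intermediate
26 | 1,2-diol from dihydroxylation of the vinyl group of 25, new carbinol undefined (formed in the flask) | COc1cc([C@H](O)[C@H]2CO[C@H](c3ccc(OCc4ccccc4)c(OCc4ccccc4)c3)[C@H]2C(O)CO)ccc1OCc1ccccc1 | intermediate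
27 | hydroxy aldehyde, open form of 28, ring and C7 configuration as in 25 (formed in the flask) | COc1cc([C@H](O)[C@H]2CO[C@H](c3ccc(OCc4ccccc4)c(OCc4ccccc4)c3)[C@H]2C=O)ccc1OCc1ccccc1 | intermediate
28 | 8-[3,4-bis(benzyloxy)phenyl]-4-[4-(benzyloxy)-3-methoxyphenyl]-3,7-dioxabicyclo[3.3.0]octan-2-ol, cis-fused, anomer mixture at the lactol carbon | COc1cc([C@@H]2OC(O)[C@@H]3[C@@H](c4ccc(OCc5ccccc5)c(OCc5ccccc5)c4)OC[C@H]23)ccc1OCc1ccccc1 | intermediate
29 | (R)-[(3R,4R,5S)-5-[3,4-bis(benzyloxy)phenyl]-4-(hydroxymethyl)oxolan-3-yl][4-(benzyloxy)-3-methoxyphenyl]methanol | COc1cc([C@H](O)[C@H]2CO[C@H](c3ccc(OCc4ccccc4)c(OCc4ccccc4)c3)[C@H]2CO)ccc1OCc1ccccc1 | intermediate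
30 | 4-[(2S,3R,4R)-4-[(R)-hydroxy(4-hydroxy-3-methoxyphenyl)methyl]-3-(hydroxymethyl)oxolan-2-yl]benzene-1,2-diol | COc1cc([C@H](O)[C@H]2CO[C@H](c3ccc(O)c(O)c3)[C@H]2CO)ccc1O | target

## Step count and risks

Total step count: 15.
Longest linear sequence: 14 steps (steps 1–9 and 11–15, from aldehyde 1). Step 10 lies on the side branch.

The three steps most likely to fail are steps 8, 7 and 12.

**1. Step 8.** The lactone enolate may expel the β-alkoxide (retro-oxa-Michael ring opening) faster than it is silylated. The ketene acetal may also be hydrolysed or C-silylated before it rearranges.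

The fallback sets out from 4 and comes back at 19. It builds the oxolane by metathesis and sets the cis pair by kinetic protonation.
- Compound 4 is semihydrogenated (H2, Pd/CaCO3 poisoned with Pb(OAc)2, quinoline, EtOAc) to the (1S,2Z)-allylic alcohol F1.
- The sodium alkoxide of F1 is alkylated with methyl 2-(bromomethyl)acrylate (NaH, THF, 0 °C) to the diene ether F2.
- Ring-closing metathesis (second-generation Grubbs catalyst, RuCl2(=CHPh)(PCy3)(H2IMes), CH2Cl2, 40 °C) closes the five-membered ring to the 2,5-dihydrofuran ester F3.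
- Copper-catalysed conjugate addition of vinylmagnesium bromide (CuBr·SMe2, THF, −78 °C) should take place anti to the aryl group and give the bromomagnesium enolate F4.
- F4 is protonated at −78 °C by a hindered phenol from the face away from the new vinyl group, which should give the cis methyl ester F5.
- F5 is converted with MeNH(OMe)·HCl and i-PrMgCl (THF, −20 °C) into Weinreb amide 19.

**2. Step 7.** Intermolecular acylation (diolide and oligomers) may outrun closure of the strained nine-membered ring. The activated acyl group may also lose the β-alkoxide by E1cB elimination.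

The fallback sets out from 11 and comes back at 14. It closes the ring at the C=C bond and never activates the acyl group.
- The caesium carboxylate of 11 is alkylated with allyl bromide 5 (Cs2CO3, DMF, rt) to the allyl ester F6.
- Ring-closing metathesis of F6 in dilute solution (second-generation Grubbs catalyst, RuCl2(=CHPh)(PCy3)(H2IMes), toluene, 1 mM, 60 °C) joins the terminal alkene to the internal one.
- The silyloxymethyl end leaves as its allyl ether. The product should be 14 as the Z-isomer, since an E-alkene is too strained in this ring.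

**3. Step 12.** Facial selectivity may be poor, because the aryl group and the branched oxolanyl group differ little in size and the bias of the substrate may oppose the catalyst. A slow reduction would also leave time for epimerisation at C4.

The fallback sets out from 24 and comes back at 25. It replaces catalyst control by substrate control with separation and recycling.
- Ketone 24 is reduced with NaBH4/CeCl3·7H2O (MeOH, −78 °C).
- Alcohol 25 is separated by chromatography from the (7S)-epimer F7.
- F7 is oxidised back to 24 with Dess–Martin periodinane (NaHCO3, CH2Cl2, 0 °C) and resubmitted.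

## Further compounds

F1 | step 8 | (1S,2Z)-1-[3,4-bis(benzyloxy)phenyl]-4-[(tert-butyldimethylsilyl)oxy]but-2-en-1-ol | O[C@H](c1ccc(OCc2ccccc2)c(OCc2ccccc2)c1)/C=C\CO[Si](C)(C)C(C)(C)C
F2 | step 8 | methyl 2-({[(1S,2Z)-1-[3,4-bis(benzyloxy)phenyl]-4-[(tert-butyldimethylsilyl)oxy]but-2-en-1-yl]oxy}methyl)prop-2-enoate | COC(=O)C(=C)CO[C@H](c1ccc(OCc2ccccc2)c(OCc2ccccc2)c1)/C=C\CO[Si](C)(C)C(C)(C)C
F3 | step 8 | methyl (5S)-5-[3,4-bis(benzyloxy)phenyl]-2,5-dihydrofuran-3-carboxylate | COC(=O)C1=C[C@@H](c2ccc(OCc3ccccc3)c(OCc3ccccc3)c2)OC1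
F4 | step 8 | bromomagnesium enolate of F5 (4,5-trans, enolate geometry undefined) | COC(O[Mg]Br)=C1CO[C@H](c2ccc(OCc3ccccc3)c(OCc3ccccc3)c2)[C@H]1C=C
F5 | step 8 | methyl (3R,4S,5S)-5-[3,4-bis(benzyloxy)phenyl]-4-ethenyloxolane-3-carboxylate | COC(=O)[C@H]1CO[C@H](c2ccc(OCc3ccccc3)c(OCc3ccccc3)c2)[C@H]1C=C
F6 | step 7 | prop-2-en-1-yl 3-{[(1S,2Z)-1-[3,4-bis(benzyloxy)phenyl]-4-[(tert-butyldimethylsilyl)oxy]but-2-en-1-yl]oxy}propanoate | C=CCOC(=O)CCO[C@H](c1ccc(OCc2ccccc2)c(OCc2ccccc2)c1)/C=C\CO[Si](C)(C)C(C)(C)C
F7 | step 12 | (S)-[(3R,4S,5S)-5-[3,4-bis(benzyloxy)phenyl]-4-ethenyloxolan-3-yl][4-(benzyloxy)-3-methoxyphenyl]methanol | COc1cc([C@@H](O)[C@H]2CO[C@H](c3ccc(OCc4ccccc4)c(OCc4ccccc4)c3)[C@H]2C=C)ccc1OCc1ccccc1
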